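**Assumptions (one line):** Target = 8-(acylphloroglucinol-methyl)-(+)-catechin, with (2R,3S) 2,3-trans configuration read from the SMILES; (+)-catechin is commercial. Numbered compounds are substrates and products. Simple reagents that add atoms are given by name and SMILES inside each step.

## Retrosynthetic overview
1. Final global debenzylation (H2, Pd) gives the target from the hexa-O-benzylated diarylmethane 10.
2. The C8–CH2–Ar bond is disconnected as a Friedel–Crafts benzylation (**proposed new step**). Tetra-O-benzyl-(+)-catechin 9 reacts at C8 with the carbenium ion of benzylic alcohol 7. 9 comes from commercial (+)-catechin, so C2 and C3 are set by the chiral pool.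
3. The acylphloroglucinol arene is built from 5-methoxyresorcinol. The order is: formylation, reduction to the Me group, Friedel–Crafts isobutyrylation, formylation at the last free C–H, O-benzylation, then reduction to the benzylic alcohol.
4. No new ring is formed. The chroman ring and its aryl rings come intact from catechin, and the second arene is only functionalised.

## Route

**Step 1**
Reactants: 1, 5-methoxybenzene-1,3-diol (3,5-dihydroxyanisole)
Product: 2, 2,4-dihydroxy-6-methoxybenzaldehyde
Conditions: POCl3, DMF, MeCN, 0 °C → rt; then aq. NaHCO3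
Reagents that add atoms: DMF (CN(C)C=O), POCl3 (O=P(Cl)(Cl)Cl)
Why: Vilsmeier–Haack formylation goes to the ring carbon between OH and OMe (para to the other OH), the most activated and least crowded site. Minor regioisomer is removed by chromatography.

**Step 2**
Reactants: 2
Product: 3, 5-methoxy-4-methylbenzene-1,3-diol
Conditions: NaBH4 (4 equiv), EtOH, 80 °C
Reagents that add atoms: none
Why: Hydride reduction of the o-hydroxybenzaldehyde gives the benzylic alcohol, which loses water to an o-quinone methide that is reduced again, so CHO becomes CH3.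

**Step 3**
Reactants: 3
Product: 4, 1-(4,6-dihydroxy-2-methoxy-3-methylphenyl)-2-methylpropan-1-one
Conditions: i-PrCO2H, BF3·OEt2, 80 °C, 3 h
Reagents that add atoms: isobutyric acid (CC(C)C(=O)O)
Why: BF3-mediated Friedel–Crafts acylation goes to the only ring position flanked by OH and OMe, the same regiochemistry as step 1. The position between the two OH groups is disfavoured sterically. The result has the ketone flanked by OMe and OH, as in the target.

**Step 4**
Reactants: 4
Product: 5, 1-(4,6-dihydroxy-5-formyl-2-methoxy-3-methylphenyl)-2-methylpropan-1-one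
Conditions: POCl3, DMF, 0 °C → rt; then aq. NaOAc
Reagents that add atoms: DMF (CN(C)C=O), POCl3 (O=P(Cl)(Cl)Cl)
Why: Vilsmeier formylation at the single remaining, phloroglucinol-type C–H between the two OH groups. The α-tertiary isopropyl ketone cannot give a chromone.

**Step 5**
Reactants: 5
Product: 6, 1-(4,6-bis(benzyloxy)-5-formyl-2-methoxy-3-methylphenyl)-2-methylpropan-1-one
Conditions: BnBr (3 equiv), K2CO3, TBAI (cat.), DMF, 60 °C
Reagents that add atoms: benzyl bromide (BrCc1ccccc1)
Why: Williamson O-benzylation of both phenols, giving protection that is removed in the last step.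

**Step 6**
Reactants: 6
Product: 7, 1-(4,6-bis(benzyloxy)-5-(hydroxymethyl)-2-methoxy-3-methylphenyl)-2-methylpropan-1-one
Conditions: NaBH4, THF/MeOH, 0 °C
Reagents that add atoms: none
Why: The unhindered aldehyde is reduced chemoselectively. The di-ortho-substituted isopropyl aryl ketone is inert under these conditions.

**Step 7**
Reactants: 8, (+)-catechin (2R,3S)
Product: 9, 5,7,3′,4′-tetra-O-benzyl-(+)-catechin
Conditions: BnBr (4.4 equiv), K2CO3, DMF, rt, 16 h
Reagents that add atoms: benzyl bromide (BrCc1ccccc1)
Why: K2CO3 alkylates the acidic phenols but not the secondary 3-OH. No stereocentre is touched, so 2R,3S is retained.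

**Step 8 (key step)**
Reactants: 7 (1.3 equiv) and 9 (1.0 equiv)
Product: 10, 8-[(2,4-bis(benzyloxy)-6-isobutyryl-... arene)methyl]-tetra-O-benzyl-(+)-catechin; full name: 1-(4,6-bis(benzyloxy)-2-methoxy-3-methyl-5-{[(2R,3S)-3-hydroxy-5,7-bis(benzyloxy)-2-(3,4-bis(benzyloxy)phenyl)chroman-8-yl]methyl}phenyl)-2-methylpropan-1-one
Conditions: Bi(OTf)3 (10 mol %), 4 Å MS, CH2Cl2, −10 °C → rt, 3 h
Reagents that add atoms: none (H2O is lost)
Why: Dehydrative Friedel–Crafts benzylation through a stabilised benzylic carbenium ion. No new stereocentre forms, and mild catalytic Lewis acid at low temperature leaves C2/C3 intact.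
Proposed new method: Bi(OTf)3 ionises the hindered benzylic alcohol 7, which has two ortho-OBn and a para-OMe, to a Tmob-type carbenium ion, and this cation is trapped by the most accessible nucleophilic carbon of 9. C8 is flanked by the tied-back pyran oxygen and one OBn, whereas C6 sits between two OBn groups, so C8 is favoured, as in C8-selective NBS bromination and C4-electrophile coupling of benzylated catechins. The closest known reactions are Lewis-acid dehydrative benzylations with Tmob/PMB-type cations and procyanidin-type C8 couplings. The new feature is coupling two tetra-ortho-hindered, polyoxygenated partners, one bearing an acyl group, with C8 regiocontrol.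

**Step 9**
Reactants: 10
Product: 11, Pilosanol B
Conditions: H2 (1 atm), Pd(OH)2/C, THF/MeOH 1:1, rt, 12 h
Reagents that add atoms: none (H2 adds only H)
Why: Hydrogenolysis removes all six O-benzyl groups. The aryl ketone, OMe, diarylmethane and the C2/C3 stereocentres survive these conditions.

## Compound list
1 | 5-methoxybenzene-1,3-diol | COc1cc(O)cc(O)c1 | starting material
2 | 2,4-dihydroxy-6-methoxybenzaldehyde | COc1cc(O)cc(O)c1C=O | intermediate
3 | 5-methoxy-4-methylbenzene-1,3-diol | COc1cc(O)cc(O)c1C | intermediate
4 | 1-(4,6-dihydroxy-2-methoxy-3-methylphenyl)-2-methylpropan-1-one | COc1c(C)c(O)cc(O)c1C(=O)C(C)C | intermediate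
5 | 3-formyl analogue of 4 | COc1c(C)c(O)c(C=O)c(O)c1C(=O)C(C)C | intermediate
6 | bis-O-benzyl aldehyde | COc1c(C)c(OCc2ccccc2)c(C=O)c(OCc2ccccc2)c1C(=O)C(C)C | intermediate
7 | bis-O-benzyl benzylic alcohol | COc1c(C)c(OCc2ccccc2)c(CO)c(OCc2ccccc2)c1C(=O)C(C)C | intermediate
8 | (+)-catechin (2R,3S) | Oc1cc(O)c2c(c1)O[C@H](c1ccc(O)c(O)c1)[C@@H](O)C2 | starting material
9 | 5,7,3′,4′-tetra-O-benzyl-(+)-catechin | O(Cc3ccccc3)c1cc(OCc3ccccc3)c2c(c1)O[C@H](c1ccc(OCc3ccccc3)c(OCc3ccccc3)c1)[C@@H](O)C2 | intermediate
10 | C8-benzylated hexa-O-benzyl diarylmethane | O(Cc3ccccc3)c1cc(OCc3ccccc3)c2c(c1Cc1c(OCc3ccccc3)c(C)c(OC)c(C(=O)C(C)C)c1OCc1ccccc1)O[C@H](c1ccc(OCc3ccccc3)c(OCc3ccccc3)c1)[C@@H](O)C2 | intermediate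
11 | Pilosanol B | COc1c(C)c(O)c(Cc2c(O)cc(O)c3c2O[C@H](c2ccc(O)c(O)c2)[C@@H](O)C3)c(O)c1C(=O)C(C)C | target

## Totals
Total steps: 9. Longest linear sequence: 8 (steps 1–6, 8, 9).

## Three steps most likely to fail
1. **Step 8 (proposed new step).** The tetra-ortho-hindered coupling may be low-yielding, or the cation may give 3-O-ether or C6 products.
   Fallback (known chemistry, different approach): brominate 9 with NBS at C8 and do Br/Li exchange with t-BuLi (3-OH as its lithium alkoxide). Add the aryllithium to aldehyde 6 at −78 °C to give the diarylmethanol, then hydrogenolyse with H2/Pd(OH)2/C. This removes the benzyl groups and the benzylic OH in one step to give 11.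
2. **Step 3 (regioselective acylation of 3).** Acylation at the OH/OH site would give the wrong isomer.
   Fallback: block the OH/OH carbon of 3 with Br (NBS, −78 °C), acylate the remaining position, and benzylate the phenols. Then do Br/Li exchange and quench with DMF to reach aldehyde 6 directly. The rest of the route is unchanged.
3. **Step 2 (CHO → CH3 on the free polyphenol).** o-Quinone methide oligomerisation can compete.
   Fallback: O-benzylate 2, reduce the protected aldehyde by ionic hydrogenation (Et3SiH/TFA), then remove the benzyl groups (H2/Pd-C) to return 3.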